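The cyclohexane ring (ring B) is disconnected by a Diels–Alder reaction. Its two adjacent unsubstituted CH2 carbons (C6, C7) are the dienophile, an ethylene equivalent (acrolein, formyl excised later). The CHMe carbon (C8), the spiro C–O carbon (C9), the quaternary carbon (C10) and the CH bearing the hydroxyisopropyl group (C5) form a 2-silyloxy-1,3-diene. One catalytic enantioselective cycloaddition forms C5–C6 and C7–C8, sets C5 and leaves a regiodefined silyl enol ether whose oxygen becomes the spiro ether oxygen. C5 then relays C10 (Mukaiyama–Michael), C8 (equilibration) and C9 (axial allylzinc addition). The tropone is annulated onto the resulting spiro α-methylene lactone.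

Key step: step 5

Remark: C4 is the carbinol carbon, C1–C3 the propanoic chain, C11 the dihydrofuran CH2; the tropone carbons are T1 (C=O), T2 (CMe), T3 (C–O), T4 (C–C11), T5 (CH), T6 (CMe), T7 (C–CO2Me). The oxazaborolidine enantiomer written in step 5 is assumed to be the one that delivers 5S; its antipode is equally available.

Step 1
Reactants: 1 methyl 2-hydroxy-2-methylpropanoate
Product: 2 methyl 2-methyl-2-(triethylsilyloxy)propanoate
Conditions: Et3SiOTf, 2,6-lutidine, CH2Cl2, 0 °C
Reagents that add atoms: triethylsilyl trifluoromethanesulfonate, CC[Si](CC)(CC)OS(=O)(=O)C(F)(F)F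
Why: Silyl triflate and a hindered pyridine base silylate even a tertiary alcohol (silyl ether protection); no stereocentre is involved.

Step 2
Reactants: 2 methyl 2-methyl-2-(triethylsilyloxy)propanoate
Product: 3 2-methyl-2-(triethylsilyloxy)propanal
Conditions: i-Bu2AlH (1.1 equiv), CH2Cl2, −78 °C; aq. potassium sodium tartrate
Reagents that add atoms: none
Why: Partial hydride reduction of an α-silyloxy ester should stop at the aldehyde because the tetrahedral aluminate survives at −78 °C until work-up.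

Step 3
Reactants: 4 pentan-3-one; 3 2-methyl-2-(triethylsilyloxy)propanal
Product: 7 (E)-4,6-dimethyl-6-(triethylsilyloxy)hept-4-en-3-one, via lithium aldolate 5 (not isolated), via mesylate 6 (not isolated)
Conditions: LiN(i-Pr)2, THF, −78 °C; then MsCl, Et3N, −78 → 0 °C; then DBU, rt
Reagents that add atoms: none
Why: Directed aldol addition to a non-enolisable aldehyde followed by mesylation and E1cB elimination (aldol condensation) should give the E enone, the bulky silyloxyisopropyl group lying trans to the acyl group.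

Step 4
Reactants: 7 (E)-4,6-dimethyl-6-(triethylsilyloxy)hept-4-en-3-one
Product: 8 (2Z,4E)-3-(tert-butyldimethylsilyloxy)-4,6-dimethyl-6-(triethylsilyloxy)hepta-2,4-diene
Conditions: t-BuMe2SiOTf, Et3N, CH2Cl2, 0 °C
Reagents that add atoms: tert-butyldimethylsilyl trifluoromethanesulfonate, CC(C)(C)[Si](C)(C)OS(=O)(=O)C(F)(F)F
Why: Soft enolisation of the ethyl ketone gives the 2-silyloxy diene, and the Z enol ether (methyl cis to oxygen) is expected because it avoids A(1,3) strain with the substituted vinyl group, so both terminal substituents point outward.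

Step 5
Reactants: 8 (2Z,4E)-3-(tert-butyldimethylsilyloxy)-4,6-dimethyl-6-(triethylsilyloxy)hepta-2,4-diene; 9 acrolein
Product: 10 (1S,2S,5R)-4-(tert-butyldimethylsilyloxy)-3,5-dimethyl-2-[2-(triethylsilyloxy)propan-2-yl]cyclohex-3-ene-1-carbaldehyde
Conditions: (S)-1-(2-methylphenyl)-3,3-diphenyltetrahydro-1H,3H-pyrrolo[1,2-c][1,3,2]oxazaborole (20 mol %), (CF3SO2)2NH (18 mol %), 9 (3 equiv), CH2Cl2, −78 → −40 °C
Reagents that add atoms: none
Why: The protonated oxazaborolidine binds acrolein and lowers its LUMO, and the electron-rich diene adds in a concerted, asynchronous [4+2] cycloaddition in which the C7–C8 bond from the enol-ether terminus leads. The closest known reaction type is the oxazaborolidinium-catalysed enantioselective Diels–Alder reaction of 2-silyloxy-1,3-dienes with enals. Ring B closes by an intermolecular suprafacial six-ring cycloaddition without a tether, the 2,3-disubstitution of the diene favouring the reactive s-cis conformer. C5 and C8 are set cis by the 4E and 2Z geometry of the diene, their absolute sense by the catalyst shielding one face of the bound enal and by the endo rule. The formyl group is excised in step 6, and C8 is corrected in step 7, so C5 is the centre that counts. Low temperature and a slight deficit of acid relative to the oxazaborolidine should protect the silyl enol ether and the allylic tertiary silyl ether.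

Step 6
Reactants: 10 (1S,2S,5R)-4-(tert-butyldimethylsilyloxy)-3,5-dimethyl-2-[2-(triethylsilyloxy)propan-2-yl]cyclohex-3-ene-1-carbaldehyde
Product: 11 tert-butyl{[(3S,6R)-2,6-dimethyl-3-[2-(triethylsilyloxy)propan-2-yl]cyclohex-1-en-1-yl]oxy}dimethylsilane
Conditions: RhCl(PPh3)3 (1.1 equiv), PhMe, 110 °C
Reagents that add atoms: none
Why: Tsuji–Wilkinson decarbonylation (formyl C–H insertion by monovalent rhodium, CO migration, C–H reductive elimination) replaces CHO by H under neutral conditions that leave the silyl enol ether and the C5 and C8 centres untouched.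

Step 7
Reactants: 11 tert-butyl{[(3S,6R)-2,6-dimethyl-3-[2-(triethylsilyloxy)propan-2-yl]cyclohex-1-en-1-yl]oxy}dimethylsilane; 12 methyl acrylate
Product: 15 3-[(1R,3S,6S)-1,3-dimethyl-2-oxo-6-[2-(triethylsilyloxy)propan-2-yl]cyclohexyl]propanoic acid, via silyl ketene acetal 13 (not isolated), via epimeric keto ester 14 (not isolated)
Conditions: 12 (1.5 equiv), (CF3SO2)2NH (2 mol %), CH2Cl2, −78 → −40 °C; then LiOH, THF/MeOH/H2O, rt; aq. HCl to pH 3
Reagents that add atoms: lithium hydroxide, [Li+].[OH-]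
Why: Triflimide-catalysed Mukaiyama–Michael addition should bring the acrylate to C10 anti to the adjacent pseudoaxial silyloxyisopropyl group on C5 and so set the quaternary centre; hydroxide then saponifies the ester and equilibrates C8 to the equatorial methyl epimer, which relieves the 1,3-diaxial methyl/methyl interaction with C10.

Step 8
Reactants: 15 3-[(1R,3S,6S)-1,3-dimethyl-2-oxo-6-[2-(triethylsilyloxy)propan-2-yl]cyclohexyl]propanoic acid; 16 methyl 2-(bromomethyl)prop-2-enoate
Product: 18 3-[(5R,6R,7S,10S)-6,10-dimethyl-3-methylidene-2-oxo-7-[2-(triethylsilyloxy)propan-2-yl]-1-oxaspiro[4.5]decan-6-yl]propanoic acid, via bromozinc alkoxide 17 (not isolated)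
Conditions: Zn dust (5 equiv, activated by Me3SiCl), 16 (3 equiv; one equivalent is quenched by the CO2H), THF, 50 °C; aq. NH4Cl
Reagents that add atoms: none
Why: In this Dreiding–Schmidt reaction (Reformatsky-type addition of a 2-alkoxycarbonylallylzinc, then lactonisation) the small allylzinc should attack the chair ketone axially, anti to the axial C10 methyl, so the new CH2 (C11) is axial and the oxygen equatorial (C9 R); the alkoxide closes 5-exo-trig on the acrylate ester, while the carboxylate cannot form the competing six-ring lactone.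

Step 9
Reactants: 18 3-[(5R,6R,7S,10S)-6,10-dimethyl-3-methylidene-2-oxo-7-[2-(triethylsilyloxy)propan-2-yl]-1-oxaspiro[4.5]decan-6-yl]propanoic acid; 4 pentan-3-one
Product: 21 3-[(2R,2'R,3'S,6'S)-2',5,6',7-tetramethyl-6-oxo-3'-[2-(triethylsilyloxy)propan-2-yl]-3a,4,5,6-tetrahydro-3H-spiro[1-benzofuran-2,1'-cyclohexan]-2'-yl]propanoic acid, via keto lactone 19 (not isolated), via hydroxy dione 20 (not isolated)
Conditions: 4 (1.2 equiv), LiN(i-Pr)2 (2.3 equiv; 1 equiv for the CO2H), THF, −78 → 0 °C; KOt-Bu (2 equiv), 40 °C; 1 M HCl; then pyridinium p-toluenesulfonate (cat.), PhMe, 4 Å MS, 80 °C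
Reagents that add atoms: none
Why: In a tandem Michael–Claisen annulation the enolate adds to the α-methylene lactone (T5–T6), its second α-carbon acylates on the lactone carbonyl (six-ring, T2–T3) releasing the C9 alkoxide, and acid lets that hydroxyl re-add to the neighbouring dione carbonyl and dehydrate to the vinylogous ester; the C9–O bond is never broken, and the new sp3 centres at T4 and T6 are uncontrolled and erased later.

Step 10
Reactants: 21 3-[(2R,2'R,3'S,6'S)-2',5,6',7-tetramethyl-6-oxo-3'-[2-(triethylsilyloxy)propan-2-yl]-3a,4,5,6-tetrahydro-3H-spiro[1-benzofuran-2,1'-cyclohexan]-2'-yl]propanoic acid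
Product: 24 3-[(2R,2'R,3'S,6'S)-6-bromo-2',5,6',8-tetramethyl-7-oxo-3'-[2-(triethylsilyloxy)propan-2-yl]-3,3a,4,7-tetrahydrospiro[cyclohepta[b]furan-2,1'-cyclohexan]-2'-yl]propanoic acid, via bis-silyl dienol ether 22 (not isolated), via dibromocyclopropane 23 (not isolated)
Conditions: LiN(i-Pr)2 (2.3 equiv), THF, −78 °C; Me3SiCl (3 equiv); solvent change to pentane; CHBr3 (2 equiv), KOt-Bu (2.5 equiv), −30 °C → rt; aq. citric acid
Reagents that add atoms: bromoform, BrC(Br)Br
Why: Kinetic α′-deprotonation of the vinylogous ester (the lithium carboxylate is a spectator) and O-silylation give a 1-alkoxy-3-silyloxy diene whose terminal silyl enol ether bond is the most nucleophilic site for dibromocarbene; the siloxydibromocyclopropane opens electrocyclically with loss of bromide and silyl (dihalocarbene one-carbon ring expansion), inserting T7 between T1 and T6.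

Step 11
Reactants: 24 3-[(2R,2'R,3'S,6'S)-6-bromo-2',5,6',8-tetramethyl-7-oxo-3'-[2-(triethylsilyloxy)propan-2-yl]-3,3a,4,7-tetrahydrospiro[cyclohepta[b]furan-2,1'-cyclohexan]-2'-yl]propanoic acid
Product: 25 3-[(2R,2'R,3'S,6'S)-6-(methoxycarbonyl)-2',5,6',8-tetramethyl-7-oxo-3'-[2-(triethylsilyloxy)propan-2-yl]-3,3a,4,7-tetrahydrospiro[cyclohepta[b]furan-2,1'-cyclohexan]-2'-yl]propanoic acid
Conditions: CO (1 atm), MeOH, Pd(OAc)2 (10 mol %), Ph2P(CH2)3PPh2 (12 mol %), Et3N, DMF, 70 °C
Reagents that add atoms: carbon monoxide, [C-]#[O+]; methanol, CO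
Why: Palladium-catalysed alkoxycarbonylation (oxidative addition of the α-bromoenone to zerovalent palladium, CO insertion, methanolysis) turns the vinyl bromide into the T7 methyl ester, while the carboxylate is not esterified under basic conditions.

Step 12
Reactants: 25 3-[(2R,2'R,3'S,6'S)-6-(methoxycarbonyl)-2',5,6',8-tetramethyl-7-oxo-3'-[2-(triethylsilyloxy)propan-2-yl]-3,3a,4,7-tetrahydrospiro[cyclohepta[b]furan-2,1'-cyclohexan]-2'-yl]propanoic acid
Product: 26 3-[(2R,2'R,3'S,6'S)-6-(methoxycarbonyl)-2',5,6',8-tetramethyl-7-oxo-3'-[2-(triethylsilyloxy)propan-2-yl]-3,7-dihydrospiro[cyclohepta[b]furan-2,1'-cyclohexan]-2'-yl]propanoic acid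
Conditions: DDQ (1.5 equiv), 1,4-dioxane, 80 °C
Reagents that add atoms: none
Why: In this quinone dehydrogenation, enolisation through T5 gives a cycloheptatrienol from which DDQ abstracts the doubly allylic T4 hydride to form a hydroxytropylium ion that loses a proton to the tropone, erasing the last uncontrolled centre.

Step 13
Reactants: 26 3-[(2R,2'R,3'S,6'S)-6-(methoxycarbonyl)-2',5,6',8-tetramethyl-7-oxo-3'-[2-(triethylsilyloxy)propan-2-yl]-3,7-dihydrospiro[cyclohepta[b]furan-2,1'-cyclohexan]-2'-yl]propanoic acid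
Product: 27 3-[(2R,2'R,3'S,6'S)-3'-(2-hydroxypropan-2-yl)-6-(methoxycarbonyl)-2',5,6',8-tetramethyl-7-oxo-3,7-dihydrospiro[cyclohepta[b]furan-2,1'-cyclohexan]-2'-yl]propanoic acid
Conditions: HF·pyridine, pyridine, THF, 0 °C → rt
Reagents that add atoms: none
Why: Buffered fluoride desilylation removes the tertiary triethylsilyl ether without the strong acid that could ionise the tertiary vinylogous-ester C9–O bond, and no stereocentre is touched.

Compound list
1 | methyl 2-hydroxy-2-methylpropanoate | COC(=O)C(C)(C)O | starting material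
2 | methyl 2-methyl-2-(triethylsilyloxy)propanoate | COC(=O)C(C)(C)O[Si](CC)(CC)CC | intermediate
3 | 2-methyl-2-(triethylsilyloxy)propanal | O=CC(C)(C)O[Si](CC)(CC)CC | intermediate
4 | pentan-3-one | CCC(=O)CC | starting material
5 | lithium 2,4-dimethyl-5-oxo-2-(triethylsilyloxy)heptan-3-olate (diastereomer mixture, not isolated) | [Li+].CCC(=O)C(C)C([O-])C(C)(C)O[Si](CC)(CC)CC | intermediate
6 | 2,4-dimethyl-5-oxo-2-(triethylsilyloxy)heptan-3-yl methanesulfonate (diastereomer mixture, not isolated) | CCC(=O)C(C)C(OS(C)(=O)=O)C(C)(C)O[Si](CC)(CC)CC | intermediate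
7 | (E)-4,6-dimethyl-6-(triethylsilyloxy)hept-4-en-3-one | CCC(=O)/C(C)=C/C(C)(C)O[Si](CC)(CC)CC | intermediate
8 | (2Z,4E)-3-(tert-butyldimethylsilyloxy)-4,6-dimethyl-6-(triethylsilyloxy)hepta-2,4-diene | C/C=C(\O[Si](C)(C)C(C)(C)C)/C(C)=C/C(C)(C)O[Si](CC)(CC)CC | intermediate
9 | acrolein (prop-2-enal) | C=CC=O | starting material
10 | (1S,2S,5R)-4-(tert-butyldimethylsilyloxy)-3,5-dimethyl-2-[2-(triethylsilyloxy)propan-2-yl]cyclohex-3-ene-1-carbaldehyde | CC(C)(C)[Si](C)(C)OC1=C(C)[C@@H](C(C)(C)O[Si](CC)(CC)CC)[C@@H](C=O)C[C@H]1C | intermediate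
11 | tert-butyl{[(3S,6R)-2,6-dimethyl-3-[2-(triethylsilyloxy)propan-2-yl]cyclohex-1-en-1-yl]oxy}dimethylsilane | CC(C)(C)[Si](C)(C)OC1=C(C)[C@@H](C(C)(C)O[Si](CC)(CC)CC)CC[C@H]1C | intermediate
12 | methyl acrylate | C=CC(=O)OC | starting material
13 | tert-butyldimethylsilyl methyl ketene acetal of keto ester 14 (not isolated) | O=C1[C@H](C)CC[C@H](C(C)(C)O[Si](CC)(CC)CC)[C@@]1(C)CC=C(OC)O[Si](C)(C)C(C)(C)C | intermediate
14 | methyl 3-[(1R,3R,6S)-1,3-dimethyl-2-oxo-6-[2-(triethylsilyloxy)propan-2-yl]cyclohexyl]propanoate (not isolated) | O=C1[C@H](C)CC[C@H](C(C)(C)O[Si](CC)(CC)CC)[C@@]1(C)CCC(=O)OC | intermediate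
15 | 3-[(1R,3S,6S)-1,3-dimethyl-2-oxo-6-[2-(triethylsilyloxy)propan-2-yl]cyclohexyl]propanoic acid | O=C1[C@@H](C)CC[C@H](C(C)(C)O[Si](CC)(CC)CC)[C@@]1(C)CCC(=O)O | intermediate
16 | methyl 2-(bromomethyl)prop-2-enoate | C=C(CBr)C(=O)OC | starting material
17 | bromozinc alkoxide of 3-[(1R,2R,3S,6S)-2-hydroxy-2-[2-(methoxycarbonyl)prop-2-en-1-yl]-1,3-dimethyl-6-[2-(triethylsilyloxy)propan-2-yl]cyclohexyl]propanoic acid (carboxyl drawn as the acid, not isolated) | Br[Zn]O[C@]1(CC(=C)C(=O)OC)[C@@H](C)CC[C@H](C(C)(C)O[Si](CC)(CC)CC)[C@@]1(C)CCC(=O)O | intermediate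
18 | 3-[(5R,6R,7S,10S)-6,10-dimethyl-3-methylidene-2-oxo-7-[2-(triethylsilyloxy)propan-2-yl]-1-oxaspiro[4.5]decan-6-yl]propanoic acid | O=C1O[C@]2(CC1=C)[C@@H](C)CC[C@H](C(C)(C)O[Si](CC)(CC)CC)[C@@]2(C)CCC(=O)O | intermediate
19 | 3-[(5R,6R,7S,10S)-6,10-dimethyl-3-(2-methyl-3-oxopentyl)-2-oxo-7-[2-(triethylsilyloxy)propan-2-yl]-1-oxaspiro[4.5]decan-6-yl]propanoic acid (epimers at the two new sp3 centres, not isolated) | O=C1O[C@]2(CC1CC(C)C(=O)CC)[C@@H](C)CC[C@H](C(C)(C)O[Si](CC)(CC)CC)[C@@]2(C)CCC(=O)O | intermediate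
20 | 3-[(1R,2R,3S,6S)-2-[(3,5-dimethyl-2,4-dioxocyclohexyl)methyl]-2-hydroxy-1,3-dimethyl-6-[2-(triethylsilyloxy)propan-2-yl]cyclohexyl]propanoic acid (epimer mixture in the dione ring, not isolated) | O[C@]1(CC2CC(C)C(=O)C(C)C2=O)[C@@H](C)CC[C@H](C(C)(C)O[Si](CC)(CC)CC)[C@@]1(C)CCC(=O)O | intermediate
21 | 3-[(2R,2'R,3'S,6'S)-2',5,6',7-tetramethyl-6-oxo-3'-[2-(triethylsilyloxy)propan-2-yl]-3a,4,5,6-tetrahydro-3H-spiro[1-benzofuran-2,1'-cyclohexan]-2'-yl]propanoic acid (epimers at C3a and C5) | O=C1C(C)=C2O[C@]3(CC2CC1C)[C@@H](C)CC[C@H](C(C)(C)O[Si](CC)(CC)CC)[C@@]3(C)CCC(=O)O | intermediate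
22 | trimethylsilyl ester and 6-O-trimethylsilyl dienol ether of 21 (epimers at C3a, not isolated) | CC1=C(O[Si](C)(C)C)C(C)=C2O[C@]3(CC2C1)[C@@H](C)CC[C@H](C(C)(C)O[Si](CC)(CC)CC)[C@@]3(C)CCC(=O)O[Si](C)(C)C | intermediate
23 | dibromocyclopropane adduct of 22 across the silyl enol ether bond (diastereomer mixture, not isolated) | CC12CC3C(=C(C)C1(O[Si](C)(C)C)C2(Br)Br)O[C@]4(C3)[C@@H](C)CC[C@H](C(C)(C)O[Si](CC)(CC)CC)[C@@]4(C)CCC(=O)O[Si](C)(C)C | intermediate
24 | 3-[(2R,2'R,3'S,6'S)-6-bromo-2',5,6',8-tetramethyl-7-oxo-3'-[2-(triethylsilyloxy)propan-2-yl]-3,3a,4,7-tetrahydrospiro[cyclohepta[b]furan-2,1'-cyclohexan]-2'-yl]propanoic acid (epimers at C3a) | O=C1C(C)=C2O[C@]3(CC2CC(C)=C1Br)[C@@H](C)CC[C@H](C(C)(C)O[Si](CC)(CC)CC)[C@@]3(C)CCC(=O)O | intermediate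
25 | 3-[(2R,2'R,3'S,6'S)-6-(methoxycarbonyl)-2',5,6',8-tetramethyl-7-oxo-3'-[2-(triethylsilyloxy)propan-2-yl]-3,3a,4,7-tetrahydrospiro[cyclohepta[b]furan-2,1'-cyclohexan]-2'-yl]propanoic acid (epimers at C3a) | O=C1C(C)=C2O[C@]3(CC2CC(C)=C1C(=O)OC)[C@@H](C)CC[C@H](C(C)(C)O[Si](CC)(CC)CC)[C@@]3(C)CCC(=O)O | intermediate
26 | 3-[(2R,2'R,3'S,6'S)-6-(methoxycarbonyl)-2',5,6',8-tetramethyl-7-oxo-3'-[2-(triethylsilyloxy)propan-2-yl]-3,7-dihydrospiro[cyclohepta[b]furan-2,1'-cyclohexan]-2'-yl]propanoic acid | COC(=O)c1c(C)cc2c(c(C)c1=O)O[C@]1(C2)[C@@H](C)CC[C@H](C(C)(C)O[Si](CC)(CC)CC)[C@@]1(C)CCC(=O)O | intermediate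
27 | 3-[(2R,2'R,3'S,6'S)-3'-(2-hydroxypropan-2-yl)-6-(methoxycarbonyl)-2',5,6',8-tetramethyl-7-oxo-3,7-dihydrospiro[cyclohepta[b]furan-2,1'-cyclohexan]-2'-yl]propanoic acid (CNP0448476.3) | COC(=O)c1c(C)cc2c(c(C)c1=O)O[C@]1(C2)[C@@H](C)CC[C@H](C(C)(C)O)[C@@]1(C)CCC(=O)O | target

Total step count: 13. Longest linear sequence: 13 steps (from 1; 4, 9, 12 and 16 are purchased).

Steps most likely to fail

Step 9. The methylene lactone may oligomerise through its own enolate before the Claisen closure. In the acid stage the tertiary C9 hydroxyl may close on the propanoic acid or ionise instead of adding to the dione. The fallback sets out from 18 and uses a soft, pre-activated donor. Base-catalysed Michael addition of commercial methyl 2-methyl-3-oxopentanoate should give the quaternary β-keto ester lactone F1, whose only enolisable ketone position is the ethyl CH2. KOt-Bu-mediated Claisen condensation on the lactone carbonyl and acid cyclodehydration should then give the ester-bearing bicyclic vinylogous ester F2. Krapcho dealkoxycarbonylation (LiCl, wet DMSO, 140 °C) comes back to the route at 21.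

Step 10. The carbene may add to the ring enol ether double bond instead of the silyl enol ether, or the cyclopropane may fail to open cleanly. The fallback builds the seven-membered ring by condensation instead. It sets out from 18: thiazolium-catalysed Stetter addition of acetaldehyde should give the acetonyl lactone F3. Knoevenagel condensation with methyl 3-oxopentanoate (TiCl4, pyridine) should give the alkylidene β-keto ester F4. LiN(SiMe3)2-mediated Claisen closure of the ethyl-ketone CH2 on the lactone carbonyl (seven-ring) and acid cyclodehydration come back to the route at 25.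

Step 5. Cycloaddition at the hindered diene terminus may be slow, so that acid-induced loss of the silyl enol ether, ionisation of the allylic tertiary silyl ether or achiral silyl-cation catalysis erodes yield and enantioselectivity. The fallback keeps the two-bond cycloaddition but uses a two-point-binding dienophile and a milder chiral catalyst. It sets out from 8: cycloaddition with 3-(prop-2-enoyl)-1,3-oxazolidin-2-one, catalysed by the Cu(SbF6)2 complex of 2,2'-(propane-2,2-diyl)bis[(4S)-4-tert-butyl-4,5-dihydro-1,3-oxazole] (divalent copper; enantiomer chosen for 5S), should give the imide F5. LiBH4 reduction should give the primary alcohol F6, and Dess–Martin oxidation (NaHCO3 buffer) comes back to the route at 10.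

Further compounds
F1 | step 9 | 3-[(5R,6R,7S,10S)-3-[2-(methoxycarbonyl)-2-methyl-3-oxopentyl]-6,10-dimethyl-2-oxo-7-[2-(triethylsilyloxy)propan-2-yl]-1-oxaspiro[4.5]decan-6-yl]propanoic acid | O=C1O[C@]2(CC1CC(C)(C(=O)OC)C(=O)CC)[C@@H](C)CC[C@H](C(C)(C)O[Si](CC)(CC)CC)[C@@]2(C)CCC(=O)O
F2 | step 9 | 3-[(2R,2'R,3'S,6'S)-5-(methoxycarbonyl)-2',5,6',7-tetramethyl-6-oxo-3'-[2-(triethylsilyloxy)propan-2-yl]-3a,4,5,6-tetrahydro-3H-spiro[1-benzofuran-2,1'-cyclohexan]-2'-yl]propanoic acid | O=C1C(C)=C2O[C@]3(CC2CC1(C)C(=O)OC)[C@@H](C)CC[C@H](C(C)(C)O[Si](CC)(CC)CC)[C@@]3(C)CCC(=O)O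
F3 | step 10 | 3-[(5R,6R,7S,10S)-6,10-dimethyl-2-oxo-3-(2-oxopropyl)-7-[2-(triethylsilyloxy)propan-2-yl]-1-oxaspiro[4.5]decan-6-yl]propanoic acid | O=C1O[C@]2(CC1CC(C)=O)[C@@H](C)CC[C@H](C(C)(C)O[Si](CC)(CC)CC)[C@@]2(C)CCC(=O)O
F4 | step 10 | 3-[(5R,6R,7S,10S)-3-[3-(methoxycarbonyl)-2-methyl-4-oxohex-2-en-1-yl]-6,10-dimethyl-2-oxo-7-[2-(triethylsilyloxy)propan-2-yl]-1-oxaspiro[4.5]decan-6-yl]propanoic acid | O=C1O[C@]2(CC1CC(C)=C(C(=O)OC)C(=O)CC)[C@@H](C)CC[C@H](C(C)(C)O[Si](CC)(CC)CC)[C@@]2(C)CCC(=O)O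
F5 | step 5 | 3-{[(1S,2S,5R)-4-(tert-butyldimethylsilyloxy)-3,5-dimethyl-2-[2-(triethylsilyloxy)propan-2-yl]cyclohex-3-en-1-yl]carbonyl}-1,3-oxazolidin-2-one | CC(C)(C)[Si](C)(C)OC1=C(C)[C@@H](C(C)(C)O[Si](CC)(CC)CC)[C@@H](C(=O)N2CCOC2=O)C[C@H]1C
F6 | step 5 | [(1S,2S,5R)-4-(tert-butyldimethylsilyloxy)-3,5-dimethyl-2-[2-(triethylsilyloxy)propan-2-yl]cyclohex-3-en-1-yl]methanol | CC(C)(C)[Si](C)(C)OC1=C(C)[C@@H](C(C)(C)O[Si](CC)(CC)CC)[C@@H](CO)C[C@H]1C
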